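# Euchrenone b2 by a one-pot triple aromatic Claisen rearrangement: synthesis proposal

## The problem

Euchrenone b2 16 is 5,7,2',4'-tetrahydroxy-6,8,3'-tris(3-methylbut-2-enyl)isoflavone: a phloroglucinol-type ring A fused to the 4-pyranone ring C, with the resorcinol-type ring B attached through the C3–C1' bond. There is no stereocentre and no alkene geometry to set, so the difficulty is purely positional: three identical prenyl chains must sit on C6, C8 and C3', each between two oxygen-bearing carbons, and ring A ends up hexasubstituted. The four phenols differ (5-OH is hydrogen-bonded to the C4 carbonyl, 7-OH is the most acidic, 2'-OH and 4'-OH are ordinary) and must be told apart, because only some of them may serve as handles. Every prenyl group lies ortho to a free phenol, so acid closes 2,2-dimethylchroman rings; the trisubstituted alkenes forbid hydrogenolysis, ring C opens at C2 with hydroxide or amines, and the polyphenoxide is air-sensitive. The closing steps must therefore be neutral and few, and direct electrophilic prenylation of the polyphenol is ruled out because it would spread over C6, C8, C3', C5' and the oxygens. The feature that opens a way is that each prenylated carbon has a phenolic oxygen as neighbour: C6 is ortho to O5, C8 to O7 and C3' to O2'. For O5 and O2' the other ortho carbon (C4a, C1') is quaternary, so each has one destination only, and O5 also lies peri to the C4 carbonyl, where a chelating Lewis acid can make its group move before the others.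

## Retrosynthesis

**16 from 15 (O4'–Si).** The last bond cut is the silyl ether on O4'. This oxygen is the one ring B oxygen that must not carry an allyl group, since from O4' a group could reach C5' as well as C3'. A silyl ether is chosen because fluoride removes it under near-neutral conditions, which spares the three o-prenylphenol units; acid-labile or hydrogenolysable groups would not. Triisopropylsilyl is preferred to a smaller silyl group because it must survive aqueous carbonate and an amidine base earlier in the route. The forward step only needs buffered fluoride.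

**15 from 13 (C6–CH2, C8–CH2, C3'–CH2).** The three aryl–CH2 bonds are cut together and each prenyl group is returned to the neighbouring oxygen as a 1,1-dimethylallyl ether, giving 13. Against electrophilic C-prenylation, this cut fixes each chain to a position through the oxygen that delivers it; against a threefold cross-coupling, it needs no carbon–halogen bonds and no protection of O5, O7 and O2', which are the carriers. Precursor 13 has no carbon substituent on either benzene ring apart from the biaryl-type bond, and all fifteen side-chain carbons come from one C5 reagent. The forward reaction must move the 5-O group first, to the 6-prenyl 5-phenol 14; the 7-O group then finds C8 as its only open ortho carbon, and the 2'-O group can only go to C3'.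

**13 from 12 (alkene from alkyne).** The three vinyl groups of 13 are traced back to the terminal alkynes of 12. Tertiary allyl aryl ethers cannot be made by direct displacement, and they ionise with zerovalent palladium or acid. They must therefore appear only after the last metal-catalysed bond formation. The tertiary propargyl ethers are accessible with catalytic CuCl2 and are inert to palladium and mild heat. The forward step must stop at the alkene on all three sites.

**12 from 11 and 2 (O2'–C).** The ring B ether is cut to the phenol 11 and 3-chloro-3-methylbut-1-yne 2. Phenol 11 has a single free hydroxyl, so no selectivity is asked. This ether is made after the biaryl-type bond because an aryl propargyl ether with an ortho bromine or ortho boron would invite intramolecular carbopalladation and would not tolerate aryllithium formation.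

**11 from 6 and 10 (C3–C1').** Cutting the C3–C1' bond gives the 3-iodochromone 6 and the arylboronate 10, two fragments of similar size. The alternative order, coupling first and etherifying ring A afterwards, is rejected: the chelated 5-OH of a finished chromone resists the bulky tertiary electrophile. The price is that two terminal alkynes ride through the coupling, so the forward reaction must cross-couple faster than it alkynylates and must tolerate the free phenol of 10.

**6 from 5 from 4 (O1–C2, C3–I, C2–Cα).** The pyranone ring is opened to the enaminone 5, and 5 is cut to the acetophenone 4 and a one-carbon formamide acetal unit. Iodine enters C3 in the ring-closing event, so no separate halogenation is needed. Neither step may heat the propargyl ethers to their own rearrangement threshold.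

**4 from 1 and 2 (two O–C bonds, via 3).** Both ethers of 4 are cut back to 2,4,6-trihydroxyacetophenone 1 and two molecules of 2. In 1 only one of the two ortho hydroxyls is tied to the acetyl carbonyl at a time. The para hydroxyl reacts first (mono-ether 3), then the free ortho hydroxyl, and the remaining chelated one is kept to become O1. This is what makes the O5 ether accessible at all.

**10 from 8 from 7 (C–B, O–Si).** The boronate 10 comes from the bromophenol 8 through the dilithio species 9, and 8 from 4-bromoresorcinol 7 by silylation of the less hindered hydroxyl para to bromine. The hydroxyl ortho to bromine stays free and becomes O2'.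

## Roads not taken

Alternative 1: the C3–C1' bond is formed inside a temporary ester bridge, which is taken down afterwards. The cut is the bond between rings B and C, made while the two are tied together. In the forward key step the aryl ester 3-(methoxymethoxy)-2-(3-methylbut-2-enyl)phenyl 3-iodo-5,7-bis(methoxymethoxy)-6,8-bis(3-methylbut-2-enyl)-4-oxo-4H-chromene-2-carboxylate A1 would cyclise with Pd(OAc)2, PCy3 and K2CO3 to the lactone-bridged isoflavone A2, in which the C2 carbonyl is tied to O2'. The merit is real: the tether makes the arylation intramolecular, so it needs no organoboron partner and is indifferent to the crowding of a 2',3'-disubstituted ring B. On that one bond it is safer than the intermolecular coupling of 6 with the electron-rich boronate 10. The weak points lie elsewhere. A1 must already carry all three prenyl groups, so the central problem of placing them is only moved into two fragment syntheses. An arylpalladium intermediate is generated next to three trisubstituted alkenes. The lactone of A2 has to be opened and the added carboxyl carbon expelled as CO2, which is harsh on a pyranone that opens with base and on o-prenylphenols. Three methoxymethyl ethers then need acid at the end. In comparison, the chosen plan couples an unprenylated, unhindered ring B in one step and has no bridge to build or take down.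

Alternative 2: the three prenyl chains are grown from ring methyl groups by a threefold benzylic cross-coupling. The cut is the three CH2–CH= bonds. In the forward key step 5,7,2',4'-tetraacetoxy-6,8,3'-tris(bromomethyl)isoflavone A3 would couple three times with tributyl(2-methylprop-1-enyl)stannane A4 under Pd(PPh3)4 to give euchrenone b2 tetraacetate A5. The merit is that the three carbons are attached to C6, C8 and C3' from the outset, so position is never in question. In this respect the road is better than any sigmatropic delivery, and the chosen plan has to set against it the single-destination carriers on O5 and O2' and the chelation-timed order in ring A. The weak points are these. Making A3 would demand exactly one radical bromination at each of three benzylic methyl positions flanked by acetoxy groups, without over-bromination or attack elsewhere. A3 is a threefold benzylic bromide, prone to solvolysis and to quinone methide formation once an acetate is lost. Three sp3–sp2 couplings consume three equivalents of the stannane A4 and leave as much organotin waste to remove. The four aryl acetates of A5 must finally be removed with base from a ring C that opens with base. In comparison, the chosen key step uses no stoichiometric reagent and produces no by-product, and its end game is a single fluoride treatment.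

Alternative 3: ring A is built last, on a preformed pyranone, by benzannulation of a ketene. The cut is C5–C6, C7–C8 and C4a–C5. In the forward key step, Wolff rearrangement of 2-(2-diazo-5-methylhex-4-enoyl)-5-[2,4-bis(methoxymethoxy)-3-(3-methylbut-2-enyl)phenyl]-4H-pyran-4-one A6 would give the pyranonyl prenyl ketene A7. Ketene A7 would add triisopropyl[(5-methylhex-4-en-1-yn-1-yl)oxy]silane A8 by [2+2] cycloaddition, four-electron ring opening and six-electron closure onto the pyranone, to give 7-O-triisopropylsilyl-2',4'-bis-O-(methoxymethyl) euchrenone b2 A9. The merits are that ring A is born fully substituted and the position of both ring A prenyl groups follows from connectivity alone, with O5 free and O7 silylated in A9. On regiochemical certainty in ring A this road is superior in principle. The weak points are these. The carbene from A6 has a CH2 group next to it, so a 1,2-hydride shift to an enone competes with the Wolff shift. The electrocyclic closure must engage the deactivated C2=C3 bond of a 4-pyranone, outside the usual range of aryl and vinyl ketenes. A6 and A8 each need several steps, and the ring B prenyl group must still be introduced separately. The two methoxymethyl ethers of A9 must be removed with acid in the presence of three o-prenylphenols. In comparison, the chosen plan uses cheap commercial aromatics, one C5 reagent for all three chains and known reaction types throughout, and it accepts an ordering problem in ring A that is addressed by chelation.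

Key step: step 9

Assumption: 3-chloro-3-methylbut-1-yne 2 is used as purchased. If it had to be made, 2-methylbut-3-yn-2-ol with concentrated HCl, CuCl and CaCl2 would give it in one operation, which is not counted.

## Route

Step 1
Reactants: 1 2,4,6-trihydroxyacetophenone; 2 3-chloro-3-methylbut-1-yne
Product: 4 1-{2-hydroxy-4,6-bis[(2-methylbut-3-yn-2-yl)oxy]phenyl}ethan-1-one, via 4-O-mono(1,1-dimethylpropargyl) ether 3 (not isolated)
Conditions: 2 (2.4 equiv), DBU (2.6 equiv), CuCl2·2H2O (1 mol%), MeCN, 0 °C → rt
Reagents that add atoms: 3-chloro-3-methylbut-1-yne (2), CC(C)(Cl)C#C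
Why: CuCl2-catalysed propargylic etherification of phenoxides through a metal-bound acetylide/allenylidene formed from 2; the para hydroxyl reacts first, then the ortho hydroxyl that is not hydrogen-bonded, while the chelated one is left for the later pyranone closure. Working at or below room temperature keeps the aryl propargyl ethers from cyclising to chromenes.

Step 2
Reactants: 4 1-{2-hydroxy-4,6-bis[(2-methylbut-3-yn-2-yl)oxy]phenyl}ethan-1-one
Product: 5 (E)-3-(dimethylamino)-1-{2-hydroxy-4,6-bis[(2-methylbut-3-yn-2-yl)oxy]phenyl}prop-2-en-1-one
Conditions: DMF-DMA (3 equiv), toluene, 75 °C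
Reagents that add atoms: N,N-dimethylformamide dimethyl acetal, COC(OC)N(C)C
Why: Condensation of the methyl ketone with the amide acetal gives the E enaminone, which supplies the future C2; the temperature stays below the threshold of the propargyl Claisen rearrangement.

Step 3
Reactants: 5 (E)-3-(dimethylamino)-1-{2-hydroxy-4,6-bis[(2-methylbut-3-yn-2-yl)oxy]phenyl}prop-2-en-1-one
Product: 6 3-iodo-5,7-bis[(2-methylbut-3-yn-2-yl)oxy]-4H-chromen-4-one
Conditions: I2 (1.5 equiv), CHCl3/MeOH, rt; aq. Na2S2O3 work-up
Reagents that add atoms: iodine, II
Why: Iodination at the enaminone α-carbon, addition of the phenol to the iminium carbon and loss of dimethylamine close the pyranone and leave iodine on C3 (iodinative enaminone cyclisation); without added amine base the terminal alkynes should not be iodinated.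

Step 4
Reactants: 7 4-bromoresorcinol
Product: 8 2-bromo-5-[(triisopropylsilyl)oxy]phenol
Conditions: TIPSCl (1.0 equiv), imidazole (2 equiv), CH2Cl2, 0 °C
Reagents that add atoms: chlorotriisopropylsilane, CC(C)[Si](Cl)(C(C)C)C(C)C
Why: Silylation of a phenol; the bulky silyl chloride should take the hydroxyl para to bromine, since the one ortho to bromine is more hindered and less nucleophilic. Any bis-silylated material should be separable.

Step 5
Reactants: 8 2-bromo-5-[(triisopropylsilyl)oxy]phenol
Product: 10 2-(4,4,5,5-tetramethyl-1,3,2-dioxaborolan-2-yl)-5-[(triisopropylsilyl)oxy]phenol, via dilithio phenolate 9 (not isolated)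
Conditions: n-BuLi (2.2 equiv), THF, −78 → 0 °C; iPrOBpin (1.5 equiv), −78 °C → rt; aq. NH4Cl
Reagents that add atoms: 2-isopropoxy-4,4,5,5-tetramethyl-1,3,2-dioxaborolane, CC(C)OB1OC(C)(C)C(C)(C)O1; n-butyllithium, [Li]CCCC (lithium of 9 only)
Why: O-Deprotonation and bromine–lithium exchange give the ortho-lithiated phenolate, which is borylated by the isopropoxy boronate; the silyl ether is para to the carbanion, so no silyl migration is possible.

Step 6
Reactants: 6 3-iodo-5,7-bis[(2-methylbut-3-yn-2-yl)oxy]-4H-chromen-4-one; 10 2-(4,4,5,5-tetramethyl-1,3,2-dioxaborolan-2-yl)-5-[(triisopropylsilyl)oxy]phenol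
Product: 11 3-{2-hydroxy-4-[(triisopropylsilyl)oxy]phenyl}-5,7-bis[(2-methylbut-3-yn-2-yl)oxy]-4H-chromen-4-one
Conditions: PdCl2(dppf) (5 mol%), Na2CO3 (2 M aq.), DME, 50 °C, degassed
Reagents that add atoms: none
Why: Suzuki–Miyaura coupling; zerovalent palladium inserts quickly into the C3–I bond of the electron-poor iodochromone, and without CuI or an amine at 50 °C transmetalation from boron should outrun alkynyl transfer from the terminal alkynes. The free ortho phenol is tolerated and emerges as the only unprotected hydroxyl.

Step 7
Reactants: 11 3-{2-hydroxy-4-[(triisopropylsilyl)oxy]phenyl}-5,7-bis[(2-methylbut-3-yn-2-yl)oxy]-4H-chromen-4-one; 2 3-chloro-3-methylbut-1-yne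
Product: 12 5,7-bis[(2-methylbut-3-yn-2-yl)oxy]-3-{2-[(2-methylbut-3-yn-2-yl)oxy]-4-[(triisopropylsilyl)oxy]phenyl}-4H-chromen-4-one
Conditions: 2 (1.5 equiv), DBU (1.6 equiv), CuCl2·2H2O (1 mol%), MeCN, 0 °C → rt
Reagents that add atoms: 3-chloro-3-methylbut-1-yne (2), CC(C)(Cl)C#C
Why: The same CuCl2-catalysed propargylic etherification as in step 1; 2'-OH is the only free hydroxyl, and the aryl triisopropylsilyl ether withstands DBU in dry acetonitrile.

Step 8
Reactants: 12 5,7-bis[(2-methylbut-3-yn-2-yl)oxy]-3-{2-[(2-methylbut-3-yn-2-yl)oxy]-4-[(triisopropylsilyl)oxy]phenyl}-4H-chromen-4-one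
Product: 13 5,7-bis[(2-methylbut-3-en-2-yl)oxy]-3-{2-[(2-methylbut-3-en-2-yl)oxy]-4-[(triisopropylsilyl)oxy]phenyl}-4H-chromen-4-one
Conditions: H2 (1 atm), Pd/CaCO3 poisoned with Pb(OAc)2 (Lindlar catalyst), quinoline, EtOAc, rt, stopped after three equivalents of H2
Reagents that add atoms: none
Why: Lindlar semihydrogenation of the three terminal alkynes to vinyl groups; the poisoned catalyst should leave the chromone C2=C3 bond, the aryl–oxygen bonds and the silyl ether untouched. The alkenes are made only here because they would not survive zerovalent palladium.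

Step 9
Reactants: 13 5,7-bis[(2-methylbut-3-en-2-yl)oxy]-3-{2-[(2-methylbut-3-en-2-yl)oxy]-4-[(triisopropylsilyl)oxy]phenyl}-4H-chromen-4-one
Product: 15 5,7-dihydroxy-3-{2-hydroxy-3-(3-methylbut-2-enyl)-4-[(triisopropylsilyl)oxy]phenyl}-6,8-bis(3-methylbut-2-enyl)-4H-chromen-4-one, via 6-prenyl 5-phenol 14 (not isolated)
Conditions: Eu(fod)3 (10 mol%), degassed toluene, 45 °C; then 110 °C, argon
Reagents that add atoms: none
Why: Eu(fod)3 (trivalent europium with three 6,6,7,7,8,8,8-heptafluoro-2,2-dimethyloctane-3,5-dionate ligands) binds the C4 carbonyl and O5 in a six-membered chelate and weakens the O5–C(CH3)2 bond, so the 5-O group shifts through a chair [3,3] transition state to C6, its only open ortho carbon because C4a is quaternary, and the dienone enolises to the chelated phenol 14 well below the temperature at which unactivated aryl ethers move. At 110 °C the 7-O group follows by the thermal aromatic Claisen rearrangement and should end on C8, since C6 is occupied and attack there would build a quaternary carbon that cannot become a phenol without a further shift; the 2'-O group moves to C3', because C1' carries ring C. Each shift inverts the allyl unit, so the tertiary oxygen-bound terminus becomes the free =C(CH3)2 end and the former vinyl CH2 forms the new aryl–CH2 bond, and tautomerisation of each ortho-dienone to the phenol drives the sequence. The closest known reactions are the aromatic Claisen rearrangement of aryl 1,1-dimethylallyl ethers to o-prenylphenols and the Eu(fod)3-catalysed Claisen rearrangement of 5-O-allyl-type flavonoid ethers. No ring closes and no stereocentre is formed. The selectivity needed is positional (C6 before C8 in ring A, C3' and not C5' in ring B); it rests on the quaternary neighbours C4a and C1' and on the chelation-timed order of the shifts. Relief of the crowded tertiary ethers lowers each barrier, so the chromone, the silyl ether and the new o-prenylphenols are not overheated.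

Step 10
Reactants: 15 5,7-dihydroxy-3-{2-hydroxy-3-(3-methylbut-2-enyl)-4-[(triisopropylsilyl)oxy]phenyl}-6,8-bis(3-methylbut-2-enyl)-4H-chromen-4-one
Product: 16 euchrenone b2 (3-[2,4-dihydroxy-3-(3-methylbut-2-enyl)phenyl]-5,7-dihydroxy-6,8-bis(3-methylbut-2-enyl)-4H-chromen-4-one)
Conditions: TBAF (1.1 equiv), AcOH (1.1 equiv), THF, 0 °C
Reagents that add atoms: none
Why: Fluoride-mediated desilylation cleaves the aryl silyl ether; buffering with acetic acid avoids a free polyphenoxide, and the absence of strong acid keeps the o-prenylphenols from closing to chromans.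

## Compound list

1 | 2,4,6-trihydroxyacetophenone | CC(=O)c1c(O)cc(O)cc1O | starting material
2 | 3-chloro-3-methylbut-1-yne | CC(C)(Cl)C#C | starting material
3 | 1-{2,6-dihydroxy-4-[(2-methylbut-3-yn-2-yl)oxy]phenyl}ethan-1-one | CC(=O)c1c(O)cc(OC(C)(C)C#C)cc1O | intermediate (not isolated)
4 | 1-{2-hydroxy-4,6-bis[(2-methylbut-3-yn-2-yl)oxy]phenyl}ethan-1-one | CC(=O)c1c(O)cc(OC(C)(C)C#C)cc1OC(C)(C)C#C | intermediate
5 | (E)-3-(dimethylamino)-1-{2-hydroxy-4,6-bis[(2-methylbut-3-yn-2-yl)oxy]phenyl}prop-2-en-1-one | CN(C)/C=C/C(=O)c1c(O)cc(OC(C)(C)C#C)cc1OC(C)(C)C#C | intermediate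
6 | 3-iodo-5,7-bis[(2-methylbut-3-yn-2-yl)oxy]-4H-chromen-4-one | O=c1c(I)coc2cc(OC(C)(C)C#C)cc(OC(C)(C)C#C)c12 | intermediate
7 | 4-bromoresorcinol (4-bromobenzene-1,3-diol) | Oc1ccc(Br)c(O)c1 | starting material
8 | 2-bromo-5-[(triisopropylsilyl)oxy]phenol | Oc1cc(O[Si](C(C)C)(C(C)C)C(C)C)ccc1Br | intermediate
9 | lithium 2-lithio-5-[(triisopropylsilyl)oxy]phenolate | [Li]Oc1cc(O[Si](C(C)C)(C(C)C)C(C)C)ccc1[Li] | intermediate (not isolated)
10 | 2-(4,4,5,5-tetramethyl-1,3,2-dioxaborolan-2-yl)-5-[(triisopropylsilyl)oxy]phenol | CC1(C)OB(OC1(C)C)c1ccc(O[Si](C(C)C)(C(C)C)C(C)C)cc1O | intermediate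
11 | 3-{2-hydroxy-4-[(triisopropylsilyl)oxy]phenyl}-5,7-bis[(2-methylbut-3-yn-2-yl)oxy]-4H-chromen-4-one | C#CC(C)(C)Oc1cc(OC(C)(C)C#C)c2c(c1)occ(-c1ccc(O[Si](C(C)C)(C(C)C)C(C)C)cc1O)c2=O | intermediate
12 | 5,7-bis[(2-methylbut-3-yn-2-yl)oxy]-3-{2-[(2-methylbut-3-yn-2-yl)oxy]-4-[(triisopropylsilyl)oxy]phenyl}-4H-chromen-4-one | C#CC(C)(C)Oc1cc(O[Si](C(C)C)(C(C)C)C(C)C)ccc1-c1coc2cc(OC(C)(C)C#C)cc(OC(C)(C)C#C)c2c1=O | intermediate
13 | 5,7-bis[(2-methylbut-3-en-2-yl)oxy]-3-{2-[(2-methylbut-3-en-2-yl)oxy]-4-[(triisopropylsilyl)oxy]phenyl}-4H-chromen-4-one (4'-O-triisopropylsilyl 5,7,2'-tris(1,1-dimethylallyl) ether of 5,7,2',4'-tetrahydroxyisoflavone) | C=CC(C)(C)Oc1cc(O[Si](C(C)C)(C(C)C)C(C)C)ccc1-c1coc2cc(OC(C)(C)C=C)cc(OC(C)(C)C=C)c2c1=O | intermediate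
14 | 5-hydroxy-6-(3-methylbut-2-enyl)-7-[(2-methylbut-3-en-2-yl)oxy]-3-{2-[(2-methylbut-3-en-2-yl)oxy]-4-[(triisopropylsilyl)oxy]phenyl}-4H-chromen-4-one | C=CC(C)(C)Oc1cc(O[Si](C(C)C)(C(C)C)C(C)C)ccc1-c1coc2cc(OC(C)(C)C=C)c(CC=C(C)C)c(O)c2c1=O | intermediate (not isolated)
15 | 5,7-dihydroxy-3-{2-hydroxy-3-(3-methylbut-2-enyl)-4-[(triisopropylsilyl)oxy]phenyl}-6,8-bis(3-methylbut-2-enyl)-4H-chromen-4-one (4'-O-triisopropylsilyl euchrenone b2) | CC(C)=CCc1c(O[Si](C(C)C)(C(C)C)C(C)C)ccc(-c2coc3c(CC=C(C)C)c(O)c(CC=C(C)C)c(O)c3c2=O)c1O | intermediate
16 | euchrenone b2 | CC(C)=CCc1c(O)ccc(-c2coc3c(CC=C(C)C)c(O)c(CC=C(C)C)c(O)c3c2=O)c1O | target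

## Step count and least certain steps

Total: 10 steps. Longest linear sequence: 8 steps (steps 1, 2, 3, 6, 7, 8, 9, 10). The ring B branch (steps 4 and 5) joins at step 6.

**Step 9 (key step).** Two processes are most likely to spoil it. The tertiary C–O bonds may break heterolytically on the Lewis acid or on long heating, so that isoprene is lost or the allyl cation returns to a wrong carbon. The 7-O group may also begin to shift onto C6 before the chelation-driven 5-O shift is finished; the 5-O group is then forced through C6 to C8 by a Cope shift and arrives inverted as a 1,1-dimethylallyl group.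

Fallback (sets out from 1, with 10 joining at the coupling, and returns at 15): plain allyl groups replace the tertiary carriers. Allyl bromide and K2CO3 in acetone should convert 1 into 1-[2,4-bis(allyloxy)-6-hydroxyphenyl]ethan-1-one F1. The conditions of steps 2 and 3 should then give (E)-1-[2,4-bis(allyloxy)-6-hydroxyphenyl]-3-(dimethylamino)prop-2-en-1-one F2 and 5,7-bis(allyloxy)-3-iodo-4H-chromen-4-one F3. Coupling of F3 with 10 as in step 6 should give 5,7-bis(allyloxy)-3-{2-hydroxy-4-[(triisopropylsilyl)oxy]phenyl}-4H-chromen-4-one F4, and a second allylation should give 5,7-bis(allyloxy)-3-{2-(allyloxy)-4-[(triisopropylsilyl)oxy]phenyl}-4H-chromen-4-one F5. Heating F5 in N,N-diethylaniline at about 190 °C should move all three allyl groups to carbon and give 6,8-diallyl-3-{3-allyl-2-hydroxy-4-[(triisopropylsilyl)oxy]phenyl}-5,7-dihydroxy-4H-chromen-4-one F6. A primary allyl ether does not ionise, and because an unsubstituted allyl group is the same from either end, direct ortho shifts and Claisen–Cope relays through C6 converge on the same 6,8-pattern whatever the order. Threefold cross-metathesis of F6 with 2-methylbut-2-ene and the second-generation Grubbs catalyst (H2IMes)(PCy3)Cl2Ru=CHPh should then give 15.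

**Step 6.** The electron-rich boronate 10, present as its ortho phenoxide in aqueous carbonate, may lose boron by protonolysis before it transmetalates. The phenoxide or hydroxide may add to C2 of the iodochromone and open the pyranone. The terminal alkynes may transfer to palladium and couple in place of the aryl group.

Fallback (sets out from 8, returns at 11): the phenol is masked for the coupling. Chloromethyl methyl ether and i-Pr2NEt should give 1-bromo-2-(methoxymethoxy)-4-[(triisopropylsilyl)oxy]benzene F7. Bromine–lithium exchange with one equivalent of n-BuLi and trapping with iPrOBpin should give 2-{2-(methoxymethoxy)-4-[(triisopropylsilyl)oxy]phenyl}-4,4,5,5-tetramethyl-1,3,2-dioxaborolane F8. Coupling of F8 with 6 under anhydrous conditions (PdCl2(dppf), K3PO4, dioxane) should give 3-{2-(methoxymethoxy)-4-[(triisopropylsilyl)oxy]phenyl}-5,7-bis[(2-methylbut-3-yn-2-yl)oxy]-4H-chromen-4-one F9. Cleavage of the aryl methoxymethyl ether of F9 with TMSOTf and 2,2'-bipyridyl in CH2Cl2 at 0 °C, followed by water, should give 11 without disturbing the propargyl and silyl ethers.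

**Step 1.** The second etherification, at the hindered ortho hydroxyl, may stall at the mono-ether 3. Forcing it invites C-propargylation of the phloroglucinol ring or thermal cyclisation of an aryl propargyl ether to a chromene.

Fallback (sets out from 1, returns at 4): the tertiary ether carbon is attached with a small, strongly activated electrophile and the alkyne is made afterwards. 2-Bromo-2-methylpropanal and K2CO3 in DMF should alkylate the para and the free ortho hydroxyl to give 2,2'-[(4-acetyl-5-hydroxy-1,3-phenylene)bis(oxy)]bis(2-methylpropanal) F10. Ohira–Bestmann homologation of both non-enolisable aldehydes of F10 (dimethyl (1-diazo-2-oxopropyl)phosphonate, K2CO3, MeOH, rt) should give 4; the chelated aryl methyl ketone should not react under these conditions.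

**Step 8.** Hydrogen uptake over three terminal alkynes may not stop evenly. Over-reduced tert-pentyl ethers cannot rearrange, and any alkyne left would cyclise to a chromene in step 9.

Fallback (sets out from 12, returns at 13): stoichiometric hydroboration and protonolysis, which cannot go past the alkene. Dicyclohexylborane (3.3 equiv) in THF at 0 °C should add to each terminal alkyne to give the tris(alkenylborane) 5,7-bis{[(3E)-4-(dicyclohexylboranyl)-2-methylbut-3-en-2-yl]oxy}-3-{2-{[(3E)-4-(dicyclohexylboranyl)-2-methylbut-3-en-2-yl]oxy}-4-[(triisopropylsilyl)oxy]phenyl}-4H-chromen-4-one F11. Protonolysis of the three alkenyl–boron bonds of F11 with acetic acid at room temperature should give 13.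

## Further compounds

F1 | step 9 | 1-[2,4-bis(allyloxy)-6-hydroxyphenyl]ethan-1-one | CC(=O)c1c(O)cc(OCC=C)cc1OCC=C
F2 | step 9 | (E)-1-[2,4-bis(allyloxy)-6-hydroxyphenyl]-3-(dimethylamino)prop-2-en-1-one | CN(C)/C=C/C(=O)c1c(O)cc(OCC=C)cc1OCC=C
F3 | step 9 | 5,7-bis(allyloxy)-3-iodo-4H-chromen-4-one | C=CCOc1cc(OCC=C)c2c(c1)occ(I)c2=O
F4 | step 9 | 5,7-bis(allyloxy)-3-{2-hydroxy-4-[(triisopropylsilyl)oxy]phenyl}-4H-chromen-4-one | C=CCOc1cc(OCC=C)c2c(c1)occ(-c1ccc(O[Si](C(C)C)(C(C)C)C(C)C)cc1O)c2=O
F5 | step 9 | 5,7-bis(allyloxy)-3-{2-(allyloxy)-4-[(triisopropylsilyl)oxy]phenyl}-4H-chromen-4-one | C=CCOc1cc(O[Si](C(C)C)(C(C)C)C(C)C)ccc1-c1coc2cc(OCC=C)cc(OCC=C)c2c1=O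
F6 | step 9 | 6,8-diallyl-3-{3-allyl-2-hydroxy-4-[(triisopropylsilyl)oxy]phenyl}-5,7-dihydroxy-4H-chromen-4-one | C=CCc1c(O[Si](C(C)C)(C(C)C)C(C)C)ccc(-c2coc3c(CC=C)c(O)c(CC=C)c(O)c3c2=O)c1O
F7 | step 6 | 1-bromo-2-(methoxymethoxy)-4-[(triisopropylsilyl)oxy]benzene | COCOc1cc(O[Si](C(C)C)(C(C)C)C(C)C)ccc1Br
F8 | step 6 | 2-{2-(methoxymethoxy)-4-[(triisopropylsilyl)oxy]phenyl}-4,4,5,5-tetramethyl-1,3,2-dioxaborolane | COCOc1cc(O[Si](C(C)C)(C(C)C)C(C)C)ccc1B1OC(C)(C)C(C)(C)O1
F9 | step 6 | 3-{2-(methoxymethoxy)-4-[(triisopropylsilyl)oxy]phenyl}-5,7-bis[(2-methylbut-3-yn-2-yl)oxy]-4H-chromen-4-one | COCOc1cc(O[Si](C(C)C)(C(C)C)C(C)C)ccc1-c1coc2cc(OC(C)(C)C#C)cc(OC(C)(C)C#C)c2c1=O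
F10 | step 1 | 2,2'-[(4-acetyl-5-hydroxy-1,3-phenylene)bis(oxy)]bis(2-methylpropanal) | CC(=O)c1c(O)cc(OC(C)(C)C=O)cc1OC(C)(C)C=O
F11 | step 8 | 5,7-bis{[(3E)-4-(dicyclohexylboranyl)-2-methylbut-3-en-2-yl]oxy}-3-{2-{[(3E)-4-(dicyclohexylboranyl)-2-methylbut-3-en-2-yl]oxy}-4-[(triisopropylsilyl)oxy]phenyl}-4H-chromen-4-one | CC(C)(/C=C/B(C1CCCCC1)C1CCCCC1)Oc1cc(O[Si](C(C)C)(C(C)C)C(C)C)ccc1-c1coc2cc(OC(C)(C)/C=C/B(C3CCCCC3)C3CCCCC3)cc(OC(C)(C)/C=C/B(C3CCCCC3)C3CCCCC3)c2c1=O
A1 | alternative 1 | 3-(methoxymethoxy)-2-(3-methylbut-2-enyl)phenyl 3-iodo-5,7-bis(methoxymethoxy)-6,8-bis(3-methylbut-2-enyl)-4-oxo-4H-chromene-2-carboxylate | COCOc1cccc(OC(=O)c2oc3c(CC=C(C)C)c(OCOC)c(CC=C(C)C)c(OCOC)c3c(=O)c2I)c1CC=C(C)C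
A2 | alternative 1 | lactone-bridged isoflavone (C2 carbonyl tied to O2') | COCOc1ccc2c(c1CC=C(C)C)oc(=O)c1oc3c(CC=C(C)C)c(OCOC)c(CC=C(C)C)c(OCOC)c3c(=O)c12
A3 | alternative 2 | 5,7,2',4'-tetraacetoxy-6,8,3'-tris(bromomethyl)isoflavone | BrCc1c(OC(C)=O)ccc(-c2coc3c(CBr)c(OC(C)=O)c(CBr)c(OC(C)=O)c3c2=O)c1OC(C)=O
A4 | alternative 2 | tributyl(2-methylprop-1-enyl)stannane | CCCC[Sn](CCCC)(CCCC)C=C(C)C
A5 | alternative 2 | euchrenone b2 tetraacetate | CC(C)=CCc1c(OC(C)=O)ccc(-c2coc3c(CC=C(C)C)c(OC(C)=O)c(CC=C(C)C)c(OC(C)=O)c3c2=O)c1OC(C)=O
A6 | alternative 3 | 2-(2-diazo-5-methylhex-4-enoyl)-5-[2,4-bis(methoxymethoxy)-3-(3-methylbut-2-enyl)phenyl]-4H-pyran-4-one | CC(C)=CCC(=[N+]=[N-])C(=O)c1cc(=O)c(-c2ccc(OCOC)c(CC=C(C)C)c2OCOC)co1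
A7 | alternative 3 | (3-methylbut-2-enyl){5-[2,4-bis(methoxymethoxy)-3-(3-methylbut-2-enyl)phenyl]-4-oxo-4H-pyran-2-yl}ketene | CC(C)=CCC(=C=O)c1cc(=O)c(-c2ccc(OCOC)c(CC=C(C)C)c2OCOC)co1
A8 | alternative 3 | triisopropyl[(5-methylhex-4-en-1-yn-1-yl)oxy]silane | CC(C)=CCC#CO[Si](C(C)C)(C(C)C)C(C)C
A9 | alternative 3 | 7-O-triisopropylsilyl-2',4'-bis-O-(methoxymethyl) euchrenone b2 | COCOc1ccc(-c2coc3c(CC=C(C)C)c(O[Si](C(C)C)(C(C)C)C(C)C)c(CC=C(C)C)c(O)c3c2=O)c(OCOC)c1CC=C(C)C
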